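**Retrosynthetic overview**

1. The ester bond between the central isocitrate carboxyl of the gem-dimethyl half and the C4 hydroxymethyl group of the other half is made by Yamaguchi esterification (35 + 36). Each C11–O ether bond comes from reductive etherification of an albicanal-type aldehyde (23, 19) with a (2R,3S)-isocitrate triester silyl ether (32, 26) made from (R)-malic acid by Fráter–Seebach alkylation.
2. Both drimane halves come from one bicyclization, run on a substrate that is racemic at C4. It should give the C4 epimers 17 and 18 of a 4-(silyloxymethyl) albicanate. 17 (equatorial CH2O) becomes the oxygenated half; 18 becomes the gem-dimethyl half after Barton–McCombie deoxygenation, so there the extra oxygen is a temporary group.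
3. Key disconnection: the acyclic keto ynenoate 10 is folded into the decalin by a chiral primary amine in one operation. Ring A closes first (C5–C10 bond), ring B second (C7–C8 bond).
4. Enabling feature: in ring B, C5 and C7 both flank C6, and C10 and C8 both flank C9, which carries C11 at a carboxyl-derived oxidation level, while C8 carries the exocyclic methylene C12. With C6 as a temporary ketone, ring B is the union of an acetonyl bis-nucleophile (C5–C6–C7) and a 2-ethynyl-enoate bis-electrophile (C10–C9(C11)–C8≡C12).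
5. 10 is assembled linearly from hydroxyacetone, a C5 chloroalkyne, CO/MeOH, Me2CuLi/I2 and ethynylzinc bromide. The C6 oxygen is removed afterwards through the tosylhydrazone.

Key step: step 8

Remark: drimane numbering is used in the explanations (C1–C10 ring carbons, C11 on C9, C12 on C8); TBDPS = tert-butyldiphenylsilyl, TES = triethylsilyl.
Remark (assumption): the facial preference of the chiral secondary enamine in step 8 is taken from the accepted model for 1-phenylethylamine ketimines (attack anti to the phenyl group). One calibration run settles which enantiomer of the amine gives the natural C5/C10 configuration.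

**Route**

Step 1
Reactants: 1 hydroxyacetone
Product: 2 1-[(tert-butyldiphenylsilyl)oxy]propan-2-one
Conditions: TBDPSCl, imidazole, CH2Cl2, 0 °C to rt
Reagents that add atoms: tert-butyl(chloro)diphenylsilane, CC(C)(C)[Si](Cl)(c1ccccc1)c1ccccc1
Why: silylation of the primary alcohol gives a robust ether that should survive every step up to the fluoride cleavages in steps 12 and 25.

Step 2
Reactants: 2 1-[(tert-butyldiphenylsilyl)oxy]propan-2-one
Product: 3 (3E)-5-[(tert-butyldiphenylsilyl)oxy]-4-methylpent-3-en-2-one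
Conditions: Ph3P=CHC(O)CH3, toluene, 110 °C
Reagents that add atoms: 1-(triphenylphosphoranylidene)propan-2-one, CC(=O)C=P(c1ccccc1)(c1ccccc1)c1ccccc1
Why: Wittig olefination of the activated alpha-silyloxy ketone with the stabilised ylide should give the trisubstituted enone mainly as the E isomer; the geometry does not matter because step 3 is not stereoselective.

Step 3
Reactants: 3 (3E)-5-[(tert-butyldiphenylsilyl)oxy]-4-methylpent-3-en-2-one; 4 (5-chloropent-1-yn-1-yl)trimethylsilane
Product: 6 rac-4-{[(tert-butyldiphenylsilyl)oxy]methyl}-4-methyl-9-(trimethylsilyl)non-8-yn-2-one, via Grignard reagent 5 (not isolated)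
Conditions: Mg, THF, 60 °C; then CuBr·SMe2 (10 mol %), 3, THF, −40 to 0 °C; aq NH4Cl
Reagents that add atoms: none
Why: copper-catalysed conjugate addition of the Grignard reagent to the beta,beta-disubstituted enone builds the quaternary carbon C4 as a racemate, which is intended because both C4 configurations are used later.

Step 4
Reactants: 6 rac-4-{[(tert-butyldiphenylsilyl)oxy]methyl}-4-methyl-9-(trimethylsilyl)non-8-yn-2-one
Product: 7 rac-4-{[(tert-butyldiphenylsilyl)oxy]methyl}-4-methylnon-8-yn-2-one
Conditions: K2CO3, MeOH, rt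
Reagents that add atoms: none
Why: methoxide-mediated protodesilylation cleaves only the alkynyl C–Si bond and frees the terminal alkyne.

Step 5
Reactants: 7 rac-4-{[(tert-butyldiphenylsilyl)oxy]methyl}-4-methylnon-8-yn-2-one
Product: 8 methyl rac-7-{[(tert-butyldiphenylsilyl)oxy]methyl}-7-methyl-9-oxodec-2-ynoate
Conditions: PdCl2 (5 mol %), CuCl2 (2.2 equiv), NaOAc (2.2 equiv), CO (1 atm), MeOH, rt
Reagents that add atoms: carbon monoxide, [C-]#[O+]; methanol, CO
Why: oxidative methoxycarbonylation of the terminal alkyne (divalent palladium catalysis with CuCl2 as oxidant) gives the 2-ynoate without touching the ketone, which an acetylide carboxylation would not tolerate.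

Step 6
Reactants: 8 methyl rac-7-{[(tert-butyldiphenylsilyl)oxy]methyl}-7-methyl-9-oxodec-2-ynoate
Product: 9 methyl (2E)-rac-7-{[(tert-butyldiphenylsilyl)oxy]methyl}-2-iodo-3,7-dimethyl-9-oxodec-2-enoate
Conditions: Me2CuLi (from CuI and MeLi), THF, −78 °C; then I2, −78 to 0 °C
Reagents that add atoms: lithium dimethylcuprate, [Li+].C[Cu-]C; iodine, II
Why: syn-carbocupration of the ynoate places the new methyl group on the beta-carbon (future C10), and iodinolysis of the alkenylcopper with retention should give the alpha-iodo enoate as one geometric isomer.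

Step 7
Reactants: 9 methyl (2E)-rac-7-{[(tert-butyldiphenylsilyl)oxy]methyl}-2-iodo-3,7-dimethyl-9-oxodec-2-enoate
Product: 10 methyl (2Z)-rac-7-{[(tert-butyldiphenylsilyl)oxy]methyl}-2-ethynyl-3,7-dimethyl-9-oxodec-2-enoate
Conditions: HC≡CZnBr (from HC≡CMgBr and ZnBr2), Pd(PPh3)4 (5 mol %), THF, rt
Reagents that add atoms: ethynylzinc bromide, C#C[Zn]Br
Why: Negishi coupling of the alkenyl iodide proceeds with retention of the double-bond geometry and installs the terminal alkyne that becomes C8 and C12.

Step 8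
Reactants: 10 methyl (2Z)-rac-7-{[(tert-butyldiphenylsilyl)oxy]methyl}-2-ethynyl-3,7-dimethyl-9-oxodec-2-enoate; 11 1-phenylethylamine, its enantiomer chosen for (1S,4aR,8aS)-15
Product: 15 methyl (1S,4aR,8aS)-5-{[(tert-butyldiphenylsilyl)oxy]methyl}-5,8a-dimethyl-2-methylidene-4-oxodecahydronaphthalene-1-carboxylate (both C5 epimers), via ketimine 12 (not isolated), via monocyclic allenoate imine 13 (not isolated), via bicyclic imine 14 (not isolated)
Conditions: 11 (1.1 equiv), 4 Å MS, TsOH (2 mol %), toluene, 60 °C; then Et3N (0.2 equiv), 90 °C; then 10% aq AcOH, THF, rt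
Reagents that add atoms: water, O
Why: Proposed new method: ketimine 12 equilibrates with its more substituted secondary enamine (C5=C6–NH), which adds in a chair-like aza-ene (Michael) fashion to C10 of the 2-ethynyl-enoate with internal N–H transfer to C9 (ring A, 6-exo-trig, C5–C10 bond); amine-mediated prototropy turns the resulting 3-butynoate into allenoate 13, whose central carbon C8 is then attacked by the regenerated, less substituted enamine (C7=C6–NH) in a second aza-ene addition that closes ring B (six-membered, attack on the sp carbon of the endocyclic C8=C9 bond, C7–C8 bond) and leaves C8=C12 as the exocyclic methylene of imine 14. The closest known reactions are the asymmetric Michael addition of chiral 1-phenylethylamine ketimines through their secondary enamine tautomers and the enamine alpha,alpha'-annulation of ketones with 2-(bromomethyl)acrylates; new are the tetrasubstituted first acceptor and the allenoate as second acceptor. C10 (quaternary) and C5 are set together in the first addition: the enamine face anti to the phenyl group of the auxiliary is attacked, and the compact chair transition state places C6 and C9 pseudo-equatorial, which gives the trans relationship of C5–H and the C10 methyl group. C9 is set by delivery of the N–H proton to the face opposite the axial C10 methyl group, and C5 and C9 remain epimerisable alpha-carbonyl centres whose stable configurations (trans ring fusion, equatorial ester) are the desired ones. Regioselectivity (C5 before C7) follows from the known preference of such imines for the more substituted enamine and from ring size, since only C5 reaches C10 through a six-membered transition state and C7 reaches C8 only once ring A exists. The neutral conditions and the built-in alpha-protonation at C9 should keep the C8=C12 bond out of conjugation with both carbonyl groups, and the racemic C4 centre should not override the auxiliary, so both C4 epimers of 15 are expected with the same C5, C9 and C10 configuration.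

Step 9
Reactants: 15 methyl (1S,4aR,8aS)-5-{[(tert-butyldiphenylsilyl)oxy]methyl}-5,8a-dimethyl-2-methylidene-4-oxodecahydronaphthalene-1-carboxylate (both C5 epimers)
Product: 16 the 4-(tosylhydrazone) of 15 (both C5 epimers)
Conditions: TsNHNH2, AcOH (cat.), EtOH, 50 °C
Reagents that add atoms: 4-methylbenzenesulfonohydrazide, Cc1ccc(cc1)S(=O)(=O)NN
Why: condensation of the C6 ketone with tosylhydrazide under weakly acidic conditions gives the hydrazone needed for a mild deoxygenation.

Step 10
Reactants: 16 the 4-(tosylhydrazone) of 15 (both C5 epimers)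
Product: 17 methyl (1S,4aR,5R,8aS)-5-{[(tert-butyldiphenylsilyl)oxy]methyl}-5,8a-dimethyl-2-methylidenedecahydronaphthalene-1-carboxylate (equatorial silyloxymethyl) and 18 its (1S,4aR,5S,8aS) epimer (axial silyloxymethyl), separated by chromatography
Conditions: catecholborane, CHCl3, 0 °C to rt; then NaOAc·3H2O, 60 °C; chromatography
Reagents that add atoms: none
Why: hydride delivery from catecholborane to the C=N bond followed by acetate-induced loss of sulfinate and N2 (reduction of a saturated tosylhydrazone to the methylene group) removes the temporary C6 oxygen without strong acid or base, so the beta,gamma-alkene should not migrate.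

Step 11
Reactants: 17 methyl (1S,4aR,5R,8aS)-5-{[(tert-butyldiphenylsilyl)oxy]methyl}-5,8a-dimethyl-2-methylidenedecahydronaphthalene-1-carboxylate
Product: 19 (1S,4aR,5R,8aS)-5-{[(tert-butyldiphenylsilyl)oxy]methyl}-5,8a-dimethyl-2-methylidenedecahydronaphthalene-1-carbaldehyde
Conditions: i-Bu2AlH (1.1 equiv), CH2Cl2, −78 °C; aq potassium sodium tartrate
Reagents that add atoms: none
Why: partial reduction of the hindered methyl ester at low temperature stops at the aluminium hemiacetal, which gives the aldehyde on work-up without touching C9.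

Step 12
Reactants: 18 methyl (1S,4aR,5S,8aS)-5-{[(tert-butyldiphenylsilyl)oxy]methyl}-5,8a-dimethyl-2-methylidenedecahydronaphthalene-1-carboxylate
Product: 20 methyl (1S,4aR,5S,8aS)-5-(hydroxymethyl)-5,8a-dimethyl-2-methylidenedecahydronaphthalene-1-carboxylate
Conditions: HF·pyridine, pyridine, THF, rt
Reagents that add atoms: none
Why: fluoride cleaves the Si–O bond under buffered conditions that leave the ester and the alkene alone.

Step 13
Reactants: 20 methyl (1S,4aR,5S,8aS)-5-(hydroxymethyl)-5,8a-dimethyl-2-methylidenedecahydronaphthalene-1-carboxylate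
Product: 21 the O-phenyl thionocarbonate of 20
Conditions: PhOC(S)Cl, pyridine, DMAP (cat.), CH2Cl2, rt
Reagents that add atoms: O-phenyl carbonochloridothioate, ClC(=S)Oc1ccccc1
Why: acylation of the primary alcohol gives the radical precursor for Barton–McCombie deoxygenation.

Step 14
Reactants: 21 the O-phenyl thionocarbonate of 20
Product: 22 methyl (1S,4aS,8aS)-5,5,8a-trimethyl-2-methylidenedecahydronaphthalene-1-carboxylate (methyl albicanate)
Conditions: Bu3SnH, AIBN (cat.), toluene, 110 °C
Reagents that add atoms: none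
Why: Barton–McCombie deoxygenation (tin radical addition to C=S, C–O fragmentation, hydrogen transfer to the neopentyl radical) turns the C4 substituent into the second methyl group and erases the C4 stereocentre.

Step 15
Reactants: 22 methyl albicanate
Product: 23 (1S,4aS,8aS)-5,5,8a-trimethyl-2-methylidenedecahydronaphthalene-1-carbaldehyde (albicanal)
Conditions: i-Bu2AlH (1.1 equiv), CH2Cl2, −78 °C; aq potassium sodium tartrate
Reagents that add atoms: none
Why: the same low-temperature partial ester reduction as in step 11 gives the aldehyde with C9 untouched.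

Step 16
Reactants: 24 dimethyl (R)-malate
Product: 25 3-tert-butyl 1,2-dimethyl (1R,2S)-1-hydroxypropane-1,2,3-tricarboxylate
Conditions: LiN(SiMe3)2 (2.2 equiv), THF, −78 °C; then BrCH2CO2t-Bu, −78 to −20 °C
Reagents that add atoms: tert-butyl bromoacetate, CC(C)(C)OC(=O)CBr
Why: Fráter–Seebach alkylation of the alkoxide enolate occurs anti to the alkoxide, which sets the new centre (S) beside the retained (R)-carbinol centre and gives the (2R,3S)-isocitrate skeleton with the side-chain carboxyl already distinguished.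

Step 17
Reactants: 25 3-tert-butyl 1,2-dimethyl (1R,2S)-1-hydroxypropane-1,2,3-tricarboxylate
Product: 26 3-tert-butyl 1,2-dimethyl (1R,2S)-1-[(triethylsilyl)oxy]propane-1,2,3-tricarboxylate
Conditions: TESCl, imidazole, DMF, 0 °C
Reagents that add atoms: chlorotriethylsilane, CC[Si](Cl)(CC)CC
Why: silylation gives the silyl ether that serves as the oxygen nucleophile in the reductive etherification.

Step 18
Reactants: 27 (R)-malic acid
Product: 29 (3R)-3-hydroxy-4-methoxy-4-oxobutanoic acid, via trifluoroacetylated anhydride 28 (not isolated)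
Conditions: (CF3CO)2O, 0 °C to rt; evaporate; then MeOH, rt
Reagents that add atoms: methanol, CO
Why: methanol opens the O-acylated cyclic anhydride at the carbonyl next to the electron-withdrawing acyloxy group and then frees the hydroxyl group, so only the C1 carboxyl is esterified and the stereocentre is not involved.

Step 19
Reactants: 29 (3R)-3-hydroxy-4-methoxy-4-oxobutanoic acid
Product: 30 1-methyl 4-(prop-2-en-1-yl) (2R)-2-hydroxybutanedioate
Conditions: KHCO3, allyl bromide, DMF, rt
Reagents that add atoms: allyl bromide, C=CCBr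
Why: carboxylate alkylation esterifies the free acid without touching the hydroxyl group.

Step 20
Reactants: 30 1-methyl 4-(prop-2-en-1-yl) (2R)-2-hydroxybutanedioate
Product: 31 3-tert-butyl 1-methyl 2-(prop-2-en-1-yl) (1R,2S)-1-hydroxypropane-1,2,3-tricarboxylate
Conditions: LiN(SiMe3)2 (2.2 equiv), THF, −78 °C; then BrCH2CO2t-Bu, −78 to −20 °C
Reagents that add atoms: tert-butyl bromoacetate, CC(C)(C)OC(=O)CBr
Why: the same anti-selective Fráter–Seebach alkylation as in step 16 gives the isocitrate triester with three different ester groups.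

Step 21
Reactants: 31 3-tert-butyl 1-methyl 2-(prop-2-en-1-yl) (1R,2S)-1-hydroxypropane-1,2,3-tricarboxylate
Product: 32 3-tert-butyl 1-methyl 2-(prop-2-en-1-yl) (1R,2S)-1-[(triethylsilyl)oxy]propane-1,2,3-tricarboxylate
Conditions: TESCl, imidazole, DMF, 0 °C
Reagents that add atoms: chlorotriethylsilane, CC[Si](Cl)(CC)CC
Why: silylation as in step 17.

Step 22
Reactants: 23 albicanal; 32 3-tert-butyl 1-methyl 2-(prop-2-en-1-yl) (1R,2S)-1-[(triethylsilyl)oxy]propane-1,2,3-tricarboxylate
Product: 33 3-tert-butyl 1-methyl 2-(prop-2-en-1-yl) (1R,2S)-1-{[(1S,4aS,8aS)-5,5,8a-trimethyl-2-methylidenedecahydronaphthalen-1-yl]methoxy}propane-1,2,3-tricarboxylate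
Conditions: Et3SiH (1.5 equiv), TMSOTf (0.2 equiv), CH2Cl2, −78 °C
Reagents that add atoms: none
Why: reductive etherification: TMSOTf promotes addition of the silyl ether oxygen to the aldehyde and the oxocarbenium ion is reduced by Et3SiH; the C–O bond of the isocitrate carbinol carbon is never broken, so its configuration is retained and no new stereocentre arises.

Step 23
Reactants: 19 (1S,4aR,5R,8aS)-5-{[(tert-butyldiphenylsilyl)oxy]methyl}-5,8a-dimethyl-2-methylidenedecahydronaphthalene-1-carbaldehyde; 26 3-tert-butyl 1,2-dimethyl (1R,2S)-1-[(triethylsilyl)oxy]propane-1,2,3-tricarboxylate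
Product: 34 3-tert-butyl 1,2-dimethyl (1R,2S)-1-{[(1S,4aR,5R,8aS)-5-{[(tert-butyldiphenylsilyl)oxy]methyl}-5,8a-dimethyl-2-methylidenedecahydronaphthalen-1-yl]methoxy}propane-1,2,3-tricarboxylate
Conditions: Et3SiH (1.5 equiv), TMSOTf (0.2 equiv), CH2Cl2, −78 °C
Reagents that add atoms: none
Why: the same reductive etherification as in step 22; the silyl ether at C4 and the tert-butyl ester should survive the catalytic silyl triflate at low temperature.

Step 24
Reactants: 33 the allyl tert-butyl methyl triester ether of the gem-dimethyl half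
Product: 35 (2S,3R)-2-[2-(tert-butoxy)-2-oxoethyl]-4-methoxy-4-oxo-3-{[(1S,4aS,8aS)-5,5,8a-trimethyl-2-methylidenedecahydronaphthalen-1-yl]methoxy}butanoic acid
Conditions: Pd(PPh3)4 (5 mol %), morpholine, THF, rt
Reagents that add atoms: none
Why: zerovalent palladium ionises the allyl ester to a pi-allyl complex that morpholine traps, which frees only the central carboxyl group under neutral conditions.

Step 25
Reactants: 34 the silyl-protected triester ether of the oxygenated half
Product: 36 3-tert-butyl 1,2-dimethyl (1R,2S)-1-{[(1S,4aR,5R,8aS)-5-(hydroxymethyl)-5,8a-dimethyl-2-methylidenedecahydronaphthalen-1-yl]methoxy}propane-1,2,3-tricarboxylate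
Conditions: HF·pyridine, pyridine, THF, rt
Reagents that add atoms: none
Why: fluoride cleavage frees the neopentyl hydroxymethyl group; tert-butyl and methyl esters are stable.

Step 26
Reactants: 35 the central acid of the gem-dimethyl half; 36 the primary alcohol of the oxygenated half
Product: 38 the bis(tert-butyl) ester of the target (ester of 35 with the hydroxymethyl group of 36), via mixed anhydride 37 (not isolated)
Conditions: 2,4,6-Cl3C6H2COCl, Et3N, toluene, rt; then 36, DMAP, rt
Reagents that add atoms: none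
Why: Yamaguchi esterification: DMAP attacks the mixed anhydride at the aliphatic carbonyl and the acylpyridinium ion acylates the hindered primary alcohol; no stereocentre is formed.

Step 27
Reactants: 38 the bis(tert-butyl) ester of the target
Product: 40 CNP0139922.2 (target diacid), via bis(trimethylsilyl) ester 39 (not isolated)
Conditions: TMSOTf, 2,6-lutidine, CH2Cl2, 0 °C; then aq KH2PO4
Reagents that add atoms: none
Why: the buffered silyl triflate converts both tert-butyl esters into trimethylsilyl esters with loss of isobutene while sparing the two exocyclic alkenes and the methyl esters, and aqueous work-up frees the two acids.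

**Compound list**

1 | hydroxyacetone | CC(=O)CO | starting material
2 | 1-[(tert-butyldiphenylsilyl)oxy]propan-2-one | CC(=O)CO[Si](c1ccccc1)(c1ccccc1)C(C)(C)C | intermediate
3 | (3E)-5-[(tert-butyldiphenylsilyl)oxy]-4-methylpent-3-en-2-one | CC(=O)/C=C(\C)CO[Si](c1ccccc1)(c1ccccc1)C(C)(C)C | intermediate
4 | (5-chloropent-1-yn-1-yl)trimethylsilane | C[Si](C)(C)C#CCCCCl | starting material
5 | [5-(trimethylsilyl)pent-4-yn-1-yl]magnesium chloride | C[Si](C)(C)C#CCCC[Mg]Cl | intermediate
6 | rac-4-{[(tert-butyldiphenylsilyl)oxy]methyl}-4-methyl-9-(trimethylsilyl)non-8-yn-2-one | CC(=O)CC(C)(CCCC#C[Si](C)(C)C)CO[Si](c1ccccc1)(c1ccccc1)C(C)(C)C | intermediate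
7 | rac-4-{[(tert-butyldiphenylsilyl)oxy]methyl}-4-methylnon-8-yn-2-one | CC(=O)CC(C)(CCCC#C)CO[Si](c1ccccc1)(c1ccccc1)C(C)(C)C | intermediate
8 | methyl rac-7-{[(tert-butyldiphenylsilyl)oxy]methyl}-7-methyl-9-oxodec-2-ynoate | COC(=O)C#CCCCC(C)(CC(C)=O)CO[Si](c1ccccc1)(c1ccccc1)C(C)(C)C | intermediate
9 | methyl (2E)-rac-7-{[(tert-butyldiphenylsilyl)oxy]methyl}-2-iodo-3,7-dimethyl-9-oxodec-2-enoate | COC(=O)/C(I)=C(/C)CCCC(C)(CC(C)=O)CO[Si](c1ccccc1)(c1ccccc1)C(C)(C)C | intermediate
10 | methyl (2Z)-rac-7-{[(tert-butyldiphenylsilyl)oxy]methyl}-2-ethynyl-3,7-dimethyl-9-oxodec-2-enoate | COC(=O)/C(C#C)=C(/C)CCCC(C)(CC(C)=O)CO[Si](c1ccccc1)(c1ccccc1)C(C)(C)C | intermediate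
11 | 1-phenylethylamine (one enantiomer; the SMILES of 11–14 and F1 omit its configuration) | CC(N)c1ccccc1 | starting material
12 | ketimine of 10 with 11 (racemic at the quaternary carbon) | COC(=O)/C(C#C)=C(/C)CCCC(C)(CC(C)=NC(C)c1ccccc1)CO[Si](c1ccccc1)(c1ccccc1)C(C)(C)C | intermediate
13 | methyl 2-{3-[(TBDPS-oxy)methyl]-1,3-dimethyl-2-[1-(1-phenylethylimino)ethyl]cyclohexyl}buta-2,3-dienoate (iminoethyl and butadienoate groups trans; C5 and C10 as in 15; both C4 epimers) | CC(=NC(C)c1ccccc1)[C@H]1C(C)(CO[Si](c2ccccc2)(c2ccccc2)C(C)(C)C)CCC[C@]1(C)C(=C=C)C(=O)OC | intermediate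
14 | N-(1-phenylethyl) ketimine of 15 (both C5 epimers) | CC(C)(C)[Si](c1ccccc1)(c1ccccc1)OCC1(C)CCC[C@]2(C)[C@@H](C(=O)OC)C(=C)CC(=NC(C)c3ccccc3)[C@@H]12 | intermediate
15 | methyl (1S,4aR,8aS)-5-{[(tert-butyldiphenylsilyl)oxy]methyl}-5,8a-dimethyl-2-methylidene-4-oxodecahydronaphthalene-1-carboxylate (both C5 epimers) | CC(C)(C)[Si](c1ccccc1)(c1ccccc1)OCC1(C)CCC[C@]2(C)[C@@H](C(=O)OC)C(=C)CC(=O)[C@@H]12 | intermediate
16 | 4-(tosylhydrazone) of 15 (both C5 epimers) | CC(C)(C)[Si](c1ccccc1)(c1ccccc1)OCC1(C)CCC[C@]2(C)[C@@H](C(=O)OC)C(=C)CC(=NNS(=O)(=O)c3ccc(C)cc3)[C@@H]12 | intermediate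
17 | methyl (1S,4aR,5R,8aS)-5-{[(tert-butyldiphenylsilyl)oxy]methyl}-5,8a-dimethyl-2-methylidenedecahydronaphthalene-1-carboxylate | CC(C)(C)[Si](c1ccccc1)(c1ccccc1)OC[C@]1(C)CCC[C@]2(C)[C@@H](C(=O)OC)C(=C)CC[C@@H]12 | intermediate
18 | methyl (1S,4aR,5S,8aS)-5-{[(tert-butyldiphenylsilyl)oxy]methyl}-5,8a-dimethyl-2-methylidenedecahydronaphthalene-1-carboxylate | CC(C)(C)[Si](c1ccccc1)(c1ccccc1)OC[C@@]1(C)CCC[C@]2(C)[C@@H](C(=O)OC)C(=C)CC[C@@H]12 | intermediate
19 | (1S,4aR,5R,8aS)-5-{[(tert-butyldiphenylsilyl)oxy]methyl}-5,8a-dimethyl-2-methylidenedecahydronaphthalene-1-carbaldehyde | CC(C)(C)[Si](c1ccccc1)(c1ccccc1)OC[C@]1(C)CCC[C@]2(C)[C@@H](C=O)C(=C)CC[C@@H]12 | intermediate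
20 | methyl (1S,4aR,5S,8aS)-5-(hydroxymethyl)-5,8a-dimethyl-2-methylidenedecahydronaphthalene-1-carboxylate | OC[C@@]1(C)CCC[C@]2(C)[C@@H](C(=O)OC)C(=C)CC[C@@H]12 | intermediate
21 | O-phenyl thionocarbonate of 20 | S=C(Oc1ccccc1)OC[C@@]1(C)CCC[C@]2(C)[C@@H](C(=O)OC)C(=C)CC[C@@H]12 | intermediate
22 | methyl (1S,4aS,8aS)-5,5,8a-trimethyl-2-methylidenedecahydronaphthalene-1-carboxylate (methyl albicanate) | C=C1CC[C@H]2C(C)(C)CCC[C@]2(C)[C@H]1C(=O)OC | intermediate
23 | (1S,4aS,8aS)-5,5,8a-trimethyl-2-methylidenedecahydronaphthalene-1-carbaldehyde (albicanal) | C=C1CC[C@H]2C(C)(C)CCC[C@]2(C)[C@H]1C=O | intermediate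
24 | dimethyl (R)-malate | COC(=O)[C@H](O)CC(=O)OC | starting material
25 | 3-tert-butyl 1,2-dimethyl (1R,2S)-1-hydroxypropane-1,2,3-tricarboxylate | O[C@@H](C(=O)OC)[C@H](CC(=O)OC(C)(C)C)C(=O)OC | intermediate
26 | 3-tert-butyl 1,2-dimethyl (1R,2S)-1-[(triethylsilyl)oxy]propane-1,2,3-tricarboxylate | CC[Si](CC)(CC)O[C@@H](C(=O)OC)[C@H](CC(=O)OC(C)(C)C)C(=O)OC | intermediate
27 | (R)-malic acid | OC(=O)[C@H](O)CC(=O)O | starting material
28 | (3R)-2,5-dioxooxolan-3-yl trifluoroacetate | O=C1[C@H](OC(=O)C(F)(F)F)CC(=O)O1 | intermediate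
29 | (3R)-3-hydroxy-4-methoxy-4-oxobutanoic acid | COC(=O)[C@H](O)CC(=O)O | intermediate
30 | 1-methyl 4-(prop-2-en-1-yl) (2R)-2-hydroxybutanedioate | COC(=O)[C@H](O)CC(=O)OCC=C | intermediate
31 | 3-tert-butyl 1-methyl 2-(prop-2-en-1-yl) (1R,2S)-1-hydroxypropane-1,2,3-tricarboxylate | O[C@@H](C(=O)OC)[C@H](CC(=O)OC(C)(C)C)C(=O)OCC=C | intermediate
32 | 3-tert-butyl 1-methyl 2-(prop-2-en-1-yl) (1R,2S)-1-[(triethylsilyl)oxy]propane-1,2,3-tricarboxylate | CC[Si](CC)(CC)O[C@@H](C(=O)OC)[C@H](CC(=O)OC(C)(C)C)C(=O)OCC=C | intermediate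
33 | 3-tert-butyl 1-methyl 2-(prop-2-en-1-yl) (1R,2S)-1-{[(1S,4aS,8aS)-5,5,8a-trimethyl-2-methylidenedecahydronaphthalen-1-yl]methoxy}propane-1,2,3-tricarboxylate | C=C1CC[C@H]2C(C)(C)CCC[C@]2(C)[C@H]1CO[C@@H](C(=O)OC)[C@H](CC(=O)OC(C)(C)C)C(=O)OCC=C | intermediate
34 | 3-tert-butyl 1,2-dimethyl (1R,2S)-1-{[(1S,4aR,5R,8aS)-5-{[(tert-butyldiphenylsilyl)oxy]methyl}-5,8a-dimethyl-2-methylidenedecahydronaphthalen-1-yl]methoxy}propane-1,2,3-tricarboxylate | CC(C)(C)[Si](c1ccccc1)(c1ccccc1)OC[C@]1(C)CCC[C@]2(C)[C@@H](CO[C@@H](C(=O)OC)[C@H](CC(=O)OC(C)(C)C)C(=O)OC)C(=C)CC[C@@H]12 | intermediate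
35 | (2S,3R)-2-[2-(tert-butoxy)-2-oxoethyl]-4-methoxy-4-oxo-3-{[(1S,4aS,8aS)-5,5,8a-trimethyl-2-methylidenedecahydronaphthalen-1-yl]methoxy}butanoic acid | C=C1CC[C@H]2C(C)(C)CCC[C@]2(C)[C@H]1CO[C@@H](C(=O)OC)[C@H](CC(=O)OC(C)(C)C)C(=O)O | intermediate
36 | 3-tert-butyl 1,2-dimethyl (1R,2S)-1-{[(1S,4aR,5R,8aS)-5-(hydroxymethyl)-5,8a-dimethyl-2-methylidenedecahydronaphthalen-1-yl]methoxy}propane-1,2,3-tricarboxylate | OC[C@]1(C)CCC[C@]2(C)[C@@H](CO[C@@H](C(=O)OC)[C@H](CC(=O)OC(C)(C)C)C(=O)OC)C(=C)CC[C@@H]12 | intermediate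
37 | mixed anhydride of 35 with 2,4,6-trichlorobenzoic acid | C=C1CC[C@H]2C(C)(C)CCC[C@]2(C)[C@H]1CO[C@@H](C(=O)OC)[C@H](CC(=O)OC(C)(C)C)C(=O)OC(=O)c1c(Cl)cc(Cl)cc1Cl | intermediate
38 | bis(tert-butyl) ester of the target (ester of acid 35 with the hydroxymethyl group of 36) | C=C1CC[C@H]2C(C)(C)CCC[C@]2(C)[C@H]1CO[C@@H](C(=O)OC)[C@H](CC(=O)OC(C)(C)C)C(=O)OC[C@]1(C)CCC[C@]2(C)[C@@H](CO[C@@H](C(=O)OC)[C@H](CC(=O)OC(C)(C)C)C(=O)OC)C(=C)CC[C@@H]12 | intermediate
39 | bis(trimethylsilyl) ester of the target | C=C1CC[C@H]2C(C)(C)CCC[C@]2(C)[C@H]1CO[C@@H](C(=O)OC)[C@H](CC(=O)O[Si](C)(C)C)C(=O)OC[C@]1(C)CCC[C@]2(C)[C@@H](CO[C@@H](C(=O)OC)[C@H](CC(=O)O[Si](C)(C)C)C(=O)OC)C(=C)CC[C@@H]12 | intermediate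
40 | CNP0139922.2 (target diacid) | C=C1CC[C@H]2C(C)(C)CCC[C@]2(C)[C@H]1CO[C@@H](C(=O)OC)[C@H](CC(=O)O)C(=O)OC[C@]1(C)CCC[C@]2(C)[C@@H](CO[C@@H](C(=O)OC)[C@H](CC(=O)O)C(=O)OC)C(=C)CC[C@@H]12 | target

**Step count and risks**

Total step count: 27. Longest linear sequence: 18 steps (steps 1–10, 12–15, 22, 24, 26, 27).

Steps most likely to fail:

1. Step 8 (proposed new method). The first aza-ene addition to the tetrasubstituted, singly activated alkene may be slow, and the second addition to the allenoate may lose out to oligomerisation of the allenoate or to drift of the double bond into conjugation. Fallback, setting out from 10 and coming back at 15, with the two bond formations separated and ring B closed by pi-acid catalysis instead of a second aza-ene step: ketimine 12 is formed as in step 8 (amine enantiomer as required for F1) but heated in toluene with MgBr2·OEt2 and without triethylamine, so that only the first intramolecular Michael addition of the chiral imine occurs and the monocyclic propargylic ester ketimine F1 results. Mild hydrolysis (aq AcOH) gives the monocyclic keto ester F2. Soft enolisation (TBSOTf, Et3N, CH2Cl2, −78 °C) gives the terminal silyl enol ether F3. A 6-exo-dig Conia-ene-type carbocyclisation of the silyl enol ether onto the terminal alkyne under cationic monovalent gold catalysis (Ph3PAuCl, AgBF4, CH2Cl2/MeOH, rt) returns 15.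

2. Step 22 (and in the same way step 23). Oxocarbenium formation between the hindered, epimerisable beta,gamma-unsaturated aldehyde and the weakly nucleophilic alpha-silyloxy ester may be slower than direct reduction of the aldehyde or loss of the C9 configuration. Fallback, setting out from 22 and coming back at 33, with the ether made by conjugate addition instead: LiAlH4 reduction of 22 gives albicanol F4. Ozonolysis (O3, CH2Cl2/MeOH, −78 °C; Me2S) gives the beta-hydroxy ketone F5. Acid-catalysed dehydration (TsOH, toluene, 80 °C) gives the alpha-methylene ketone F6. Oxa-Michael addition of alcohol 31 (PMe3 cat., CH2Cl2, rt) gives the beta-alkoxy ketone F7, in which C9 can settle as the equatorial epimer. Takai–Lombardo methylenation (Zn, CH2Br2, TiCl4, THF) returns 33.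

3. Step 9. Condensation at the hindered C6 carbonyl may be sluggish, and under the acidic conditions the exocyclic double bond may move into conjugation with the C=N bond. Fallback, setting out from 15 and coming back at 17 and 18, with a radical C–O cleavage instead of the hydrazone reduction: NaBH4 with CeCl3·7H2O (MeOH, −40 °C) gives the C6 alcohol F8. PhOC(S)Cl, DMAP and pyridine give its thionocarbonate F9. Bu3SnH with AIBN (toluene, 110 °C) removes the oxygen, and chromatography gives 17 and 18.

Further compounds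
F1 | step 8 | methyl 2-{3-[(TBDPS-oxy)methyl]-1,3-dimethyl-2-[1-(1-phenylethylimino)ethyl]cyclohexyl}but-3-ynoate (ring substituents trans; C4 and C9 epimers) | CC(=NC(C)c1ccccc1)[C@H]1C(C)(CO[Si](c2ccccc2)(c2ccccc2)C(C)(C)C)CCC[C@]1(C)C(C#C)C(=O)OC
F2 | step 8 | methyl 2-{2-acetyl-3-[(TBDPS-oxy)methyl]-1,3-dimethylcyclohexyl}but-3-ynoate (ring substituents trans; C4 and C9 epimers) | CC(=O)[C@H]1C(C)(CO[Si](c2ccccc2)(c2ccccc2)C(C)(C)C)CCC[C@]1(C)C(C#C)C(=O)OC
F3 | step 8 | tert-butyldimethylsilyl enol ether of F2 at the acetyl group | C=C(O[Si](C)(C)C(C)(C)C)[C@H]1C(C)(CO[Si](c2ccccc2)(c2ccccc2)C(C)(C)C)CCC[C@]1(C)C(C#C)C(=O)OC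
F4 | step 22 | [(1S,4aS,8aS)-5,5,8a-trimethyl-2-methylidenedecahydronaphthalen-1-yl]methanol (albicanol) | C=C1CC[C@H]2C(C)(C)CCC[C@]2(C)[C@H]1CO
F5 | step 22 | (1S,4aS,8aS)-1-(hydroxymethyl)-5,5,8a-trimethyloctahydronaphthalen-2(1H)-one | O=C1CC[C@H]2C(C)(C)CCC[C@]2(C)[C@H]1CO
F6 | step 22 | (4aS,8aS)-5,5,8a-trimethyl-1-methylideneoctahydronaphthalen-2(1H)-one | O=C1CC[C@H]2C(C)(C)CCC[C@]2(C)C1=C
F7 | step 22 | 3-tert-butyl 1-methyl 2-(prop-2-en-1-yl) (1R,2S)-1-{[(1S,4aS,8aS)-5,5,8a-trimethyl-2-oxodecahydronaphthalen-1-yl]methoxy}propane-1,2,3-tricarboxylate | O=C1CC[C@H]2C(C)(C)CCC[C@]2(C)[C@H]1CO[C@@H](C(=O)OC)[C@H](CC(=O)OC(C)(C)C)C(=O)OCC=C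
F8 | step 9 | methyl (1S,4aR,8aS)-5-{[(tert-butyldiphenylsilyl)oxy]methyl}-4-hydroxy-5,8a-dimethyl-2-methylidenedecahydronaphthalene-1-carboxylate (both C5 epimers) | CC(C)(C)[Si](c1ccccc1)(c1ccccc1)OCC1(C)CCC[C@]2(C)[C@@H](C(=O)OC)C(=C)CC(O)[C@@H]12
F9 | step 9 | O-phenyl thionocarbonate of F8 | CC(C)(C)[Si](c1ccccc1)(c1ccccc1)OCC1(C)CCC[C@]2(C)[C@@H](C(=O)OC)C(=C)CC(OC(=S)Oc3ccccc3)[C@@H]12
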